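## Analysis of the target

- Target 25 is a bicyclo[3.2.1]octane neolignan. The locants used throughout are: C1 the allyl-bearing bridgehead, C2 the methylene, C3 the methoxy-bearing CH, C4 the ketone, C5 the methoxy-bearing bridgehead, C6 the aryl carbon, C7 the methyl carbon, C8 the carbinol bridge, C9–C11 the allyl group.
- Two rings share C1, C8 and C5: the five-membered ring C1–C7–C6–C5–C8 and the six-membered ring C1–C2–C3–C4–C5–C8.
- Eight ring carbons carry six stereocentres (1S,3S,5S,6S,7R,8S), two of them quaternary (C1 all-carbon, C5 oxygenated).
- The aryl group at C6 is endo and trans to the exo methyl at C7. The C8 hydroxyl lies over the six-membered ring (syn to C2–C4). The C3 methoxy group lies on the other face of that ring, towards the C6–C7 bridge.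
- Sensitive groups are the β-hydroxy ketone C8(OH)–C5–C4(=O), which can open by retro-aldol cleavage, the epimerisable α-methoxy centre C3, the free phenol, and the terminal alkene, which excludes hydrogenation.
- The synthesis is hard for three reasons: the two bridgehead quaternary carbons flank every other centre, the aryl group must sit on the concave side trans to methyl, and C3 and C8 must be set on the finished cage against the steric bias of the exo methyl and the endo aryl.
- The strategy rests on the five-membered ring C1–C7–C6–C5–C8. With C8 as a carbonyl it is a cyclopentanone whose β-carbons C6 and C7 carry the trans aryl/methyl pair and whose α-carbons C1 and C5 are the two anchoring points of the C2–C3–C4 bridge. That is the pattern a conrotatory 4π closure of a divinyl ketone produces.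

## Retrosynthetic reasoning

**25 ⇒ 24 (C3–H and two O–Si bonds).** C3 is the only enolisable carbon of the cage and the only centre not fixed by ring constraints. It is therefore carried as the sp2 carbon of a C3=C4 silyl enol ether in 24 and created last. One desilylation frees the phenol and the C4 enolate, and the forward step must put the proton on the face of C3 that looks at C8.

**24 ⇒ 23 (C8–H).** The carbinol is traced to the bridging ketone of 23. The cut is made here because C8 has to be a carbonyl for the ring-forming steps before it. The forward reduction must place hydrogen on the face that carries the exo C7 methyl, so that the hydroxyl ends over the six-membered ring.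

**23 ⇒ 22 ⇒ 21 (no skeletal bond; oxidation levels at C4 and C8).** The aldol that builds the cage gives C4 as an alcohol and C8 as a ketone, the reverse of the target. Oxidation of 21 gives diketone 22. Because C1 and C5 are quaternary, 22 can enolise only towards C3, so one enol silane (23) forms. It masks C4 during the C8 reduction and merges both C3 epimers.

**21 ⇒ 20 (C4–C5).** The bond between the ketone α-carbon C5 and the carbinol carbon C4 is an aldol bond. Cutting it opens the six-membered ring to cyclopentanone 20 with a tethered aldehyde. The tether from C1 can reach only one face of C5, so the forward closure fixes C5 and puts the aryl group endo without a selectivity question.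

**20 ⇒ 15 + 18 (C1–C2).** The 1,5-relation between the C8 ketone and the C4 aldehyde is a Michael retron. C1–C2 is cut to the C1 enol silane 15 and 2-methoxyacrolein 18, which brings C2, C3 with its methoxy group, and C4 in the right oxidation state. The forward step must create the quaternary C1 anti to the neighbouring C7 methyl, and it needs the enol ether double bond at C1=C8 and nowhere else.

**15 ⇒ 13 + 14 (C6–C7, and C5–H).** The cyclopentene is opened between the two β-carbons to the acyclic dienone 13. Triethylsilane 14 supplies the hydrogen at C5 and the silyl group on oxygen. This one cut removes the ring and both stereocentres C6 and C7, and it explains why the enol silane sits at C1. The forward step is the key step.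

**13 ⇒ 10 + 2 (C5=C6 alkene).** The (Z)-enol ether alkene is an aldol-condensation retron: methoxymethyl ketone 10 and silyl-protected isovanillin 2, the latter from isovanillin 1.

**10 ⇒ 9 ⇒ 8 ⇒ 6 + 7, and 6 ⇒ 3 + 4.** The methoxymethyl group is attached to the acyl carbon through amide 9, made from ester 8. The (E)-alkene of 8 (future C1=C7) comes from a Wittig reaction of allyl-substituted ylide 6 with acetaldehyde 7. Ylide 6 is the C-allylation product of commercial ylide 3 with allyl bromide 4. Acceptor 18 is made in one step from methoxyacetaldehyde 16.

## Alternatives that were turned down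

**Alternative 1:** Ring-rearrangement metathesis.
- Disconnection: the C2=C3 bond of enone A2, with the allyl alkene C10=C11 as a second retron. This leads to A1, a cyclopentane with a cyclobutene spiro-fused at C1 and a 2-methoxyacryloyl group on C5.
- Forward key step: a ruthenium alkylidene opens the strained C2=C10 bond of A1, and the new C2 carbene closes onto the enone methylene. This forms the six-membered ring and reveals the allyl group.
- For it: A2 already has the ketone at C4 and oxygen at C8 in their final oxidation states, so no redox transposition and no late C8 reduction are needed. The step is strain-driven and both bridgeheads are in place beforehand. On these points it is stronger than the chosen route.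
- Against it: all the hard work is moved into A1, which needs C1, C5, C6, C7 and C8 set on a cyclopentane by chemistry still to be devised. The closure is onto an electron-rich, 1,1-disubstituted captodative alkene. The C2=C3 bond of A2 must then be reduced beside a terminal alkene, which brings back the C3 protonation problem.
- Comparison: the chosen route builds the cyclopentane and C6/C7 in one catalytic step from an achiral chain; alternative 1 would spend many steps reaching A1.

**Alternative 2:** Cycloaddition, then α-ketol shift.
- Disconnection: the C5–C6 bond of A4, traced by a 1,2-shift to a C4–C6 bond in the bicyclo[2.2.2]octenone A3, which a masked-quinone Diels–Alder reaction would provide.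
- Forward key step: an alkoxide base turns the bridgehead C4 hydroxyl of A3 into an alkoxide, and C6 migrates from C4 to the C5 carbonyl. This gives the bicyclo[3.2.1] skeleton of A4.
- For it: it is the shortest path to the carbon skeleton. The cycloaddition transfers alkene geometry stereospecifically into the trans C6/C7 relation and sets C1 at the same time. In convergence and step count to the cage it is stronger than the chosen route.
- Against it: the cycloaddition of achiral partners gives a racemate and has its own regio- and endo/exo questions. The ketol shift is an equilibrium whose direction is not assured. A4 carries a tertiary C5 hydroxyl that must be methylated next to a ketone under conditions that invite a reverse shift. The C8 ketal, the C2=C3 bond and C3 all remain to be dealt with.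
- Comparison: the chosen route sets absolute configuration by catalysis, carries the C5 methoxy group from the start and depends on no ketol equilibrium.

**Alternative 3:** Three-component coupling.
- Disconnection: C7–CH3, C1–C2 and C4–C5 of A6, back to the 2-allyl-4-aryl-5-methoxycyclopentenone A5.
- Forward key step: a methyl cuprate adds to C7 of A5 anti to the C6 aryl group. The C1 enolate, trapped as a silyl enol ether, adds to 2-methoxyacrolein 18, and an aldol closes C4–C5.
- For it: conjugate addition with enolate trapping is among the most reliable ways to set a trans vicinal pair and a regiodefined enolate. The endgame is the same as in the chosen route. In the reliability of the individual operations it is stronger.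
- Against it: A5 must be made as a single enantiomer with the C6 centre and the C5 methoxy group in place. Its C6 hydrogen is γ to the enone and benzylic, so A5 is prone to racemisation through the dienolate. Its preparation adds a separate multi-step sequence.
- Comparison: the chosen route reaches the same kind of C1 enol silane (15) in one step from an acyclic, achiral dienone, creating C6 and C7 together. It accepts a less precedented key step in return for a shorter route.

Key step: step 8

Assumption: the acid is taken as whichever enantiomer induces the sense of conrotation that gives (3R,4S,5R)-15.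

## Route

Step 1
Reactants: 1 isovanillin
Product: 2 3-(tert-butyldimethylsilyloxy)-4-methoxybenzaldehyde
Conditions: TBSCl, imidazole, DMF, rt
Reagents that add atoms: tert-butyldimethylsilyl chloride, CC(C)(C)[Si](C)(C)Cl
Why: Imidazole-mediated phenol silylation; the aryl silyl ether keeps the aldehyde electrophilic in step 6 and keeps the phenol from consuming silyl cation in step 8.

Step 2
Reactants: 3 ethyl (triphenylphosphoranylidene)acetate; 4 allyl bromide
Product: 6 ethyl 2-(triphenylphosphoranylidene)pent-4-enoate, via phosphonium bromide 5 (not isolated)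
Conditions: EtOAc, reflux; then 2 M NaOH, CH2Cl2, 0 °C
Reagents that add atoms: none
Why: SN2 C-alkylation of the stabilised ylide by the allylic bromide gives the phosphonium salt, which NaOH deprotonates to the α-allyl ylide; this introduces the future C1 allyl group.

Step 3
Reactants: 6 ethyl 2-(triphenylphosphoranylidene)pent-4-enoate; 7 acetaldehyde
Product: 8 ethyl (2E)-2-ethylidenepent-4-enoate
Conditions: CH3CHO (excess), CH2Cl2, sealed tube, 40 °C
Reagents that add atoms: none
Why: Wittig olefination of an α-substituted ester-stabilised ylide with an aliphatic aldehyde is E-selective, so the methyl group ends trans to the carbonyl, the geometry that places it outside in the cation of step 8.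

Step 4
Reactants: 8 ethyl (2E)-2-ethylidenepent-4-enoate
Product: 9 (2E)-2-ethylidene-N-methoxy-N-methylpent-4-enamide
Conditions: MeNH(OMe)·HCl, i-PrMgCl, THF, −20 °C
Reagents that add atoms: N,O-dimethylhydroxylamine hydrochloride, CNOC.Cl
Why: Aminolysis of the ester by the magnesium amide gives the Weinreb amide; conjugate addition to the α-branched enoate is not expected at this temperature.

Step 5
Reactants: 9 (2E)-2-ethylidene-N-methoxy-N-methylpent-4-enamide
Product: 10 (3E)-3-ethylidene-1-methoxyhex-5-en-2-one
Conditions: Bu3SnCH2OMe, n-BuLi, THF, −78 °C; then 9, −78 °C; aq. NH4Cl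
Reagents that add atoms: tributyl(methoxymethyl)stannane, CCCC[Sn](CCCC)(CCCC)COC
Why: Tin–lithium exchange gives the methoxymethyl organolithium, which adds once to the Weinreb amide because the chelated tetrahedral intermediate survives until work-up.

Step 6
Reactants: 10 (3E)-3-ethylidene-1-methoxyhex-5-en-2-one; 2 3-(tert-butyldimethylsilyloxy)-4-methoxybenzaldehyde
Product: 11 (4E)-1-[3-(tert-butyldimethylsilyloxy)-4-methoxyphenyl]-4-ethylidene-1-hydroxy-2-methoxyhept-6-en-3-one (diastereomer mixture)
Conditions: LiN(i-Pr)2, THF, −78 °C; then 2; aq. NH4Cl
Reagents that add atoms: none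
Why: Kinetic deprotonation occurs at the methylene between carbonyl and methoxy group, not at the vinylogous positions, and the enolate adds to the non-enolisable aldehyde (aldol addition, forming the future C5–C6 bond); both new centres are removed in step 7.

Step 7
Reactants: 11 (4E)-1-[3-(tert-butyldimethylsilyloxy)-4-methoxyphenyl]-4-ethylidene-1-hydroxy-2-methoxyhept-6-en-3-one
Product: 13 (1Z,4E)-1-[3-(tert-butyldimethylsilyloxy)-4-methoxyphenyl]-2-methoxy-4-(prop-2-en-1-yl)hexa-1,4-dien-3-one, via mesylate 12 (not isolated)
Conditions: MsCl, Et3N, CH2Cl2, 0 °C; then DBU, rt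
Reagents that add atoms: none
Why: Mesylation followed by E1cB elimination through the enolate gives the thermodynamically preferred (Z)-enol ether with aryl trans to the acyl group, the geometry that places aryl outside in step 8.

Step 8
Reactants: 13 (1Z,4E)-1-[3-(tert-butyldimethylsilyloxy)-4-methoxyphenyl]-2-methoxy-4-(prop-2-en-1-yl)hexa-1,4-dien-3-one; 14 triethylsilane
Product: 15 triethyl{[(3R,4S,5R)-4-[3-(tert-butyldimethylsilyloxy)-4-methoxyphenyl]-5-methoxy-3-methyl-2-(prop-2-en-1-yl)cyclopent-1-en-1-yl]oxy}silane
Conditions: [3,3'-(2,4,6-i-Pr3C6H2)2-BINOL]P(=O)NHSO2CF3 (10 mol %; the antipode that gives 15), Et3SiH (3 equiv), CHCl3, −20 °C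
Reagents that add atoms: none
Why: Proposed new method: the acid (or the silyl phosphoramide it forms with 14) activates the carbonyl oxygen of 13 to a 3-oxypentadienyl cation that the two α-substituents (methoxy, allyl) hold U-shaped with aryl and methyl both outside, and thermal conrotatory 4π electrocyclisation joins C6 to C7 and closes the five-membered ring C1–C7–C6–C5–C8 in a pericyclic ring closure. The closest known reactions are the chiral N-triflylphosphoramide-catalysed Nazarov cyclisation of 2-alkoxy dienones and the Lewis acid/Et3SiH reductive (interrupted) Nazarov cyclisation; what is new is their union, which is reasonable because hydride transfer from 14 to the oxyallyl cation leaves Et3Si+ paired with the chiral anion, and this silylates the enol oxygen and passes the proton (or the silyl group) on to the next molecule of 13. C6 and C7 are formed together: their trans relation follows stereospecifically from conrotation of the (1Z,4E) geometry, and their absolute sense from the chiral counter-anion, which stays ion-paired or hydrogen-bonded to the cation and favours one direction of conrotation. The methoxy group turns the C5 terminus of the oxyallyl cation into an oxocarbenium ion, so hydride enters at C5 (anti to the C6 aryl) and the enol ether double bond is left at C1=C8; the C5 configuration is lost again in step 11. The step therefore needs torquoselectivity (catalyst), regioselective capture (2-methoxy group) and capture that outruns loss of the C6 proton, for which excess 14 in a non-basic medium is used. The regiodefined C1 enol silane is what allows step 10 to proceed without enolate equilibration.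

Step 9
Reactants: 16 methoxyacetaldehyde
Product: 18 2-methoxyacrolein, via Mannich base 17 (not isolated)
Conditions: CH2=NMe2+ I−, Et3N, CH2Cl2, rt; used as a fresh solution
Reagents that add atoms: N,N-dimethylmethyleneiminium iodide (Eschenmoser's salt), C=[N+](C)C.[I-]
Why: Mannich α-aminomethylation of the aldehyde followed by β-elimination of dimethylamine is the standard α-methylenation of alkoxyacetaldehydes.

Step 10
Reactants: 15 triethylsilyl enol ether from step 8; 18 2-methoxyacrolein
Product: 20 3-[(1S,2R,3S,4R)-3-[3-(tert-butyldimethylsilyloxy)-4-methoxyphenyl]-4-methoxy-2-methyl-5-oxo-1-(prop-2-en-1-yl)cyclopentyl]-2-methoxypropanal (both epimers at the propanal α-carbon), via aldehyde enol triethylsilyl ether 19 (not isolated)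
Conditions: Sc(OTf)3 (10 mol %), CH2Cl2, −78 °C; then 1 M HCl, THF, 0 °C
Reagents that add atoms: none
Why: Mukaiyama–Michael addition: the Lewis acid complex of 18 behaves as a 2-methoxyallyl cation whose methylene terminus is attacked by C1 of the enol silane, forming C1–C2 and the quaternary centre anti to the adjacent C7 methyl (and so cis to the C6 aryl), as in enolate trapping after conjugate addition to cyclopentenones. Silyl transfer gives the aldehyde enol silyl ether, which is hydrolysed on work-up; C3 is formed unselectively and is corrected in step 15.

Step 11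
Reactants: 20 keto aldehyde from step 10
Product: 21 (1S,5R,6S,7R)-6-[3-(tert-butyldimethylsilyloxy)-4-methoxyphenyl]-4-hydroxy-3,5-dimethoxy-7-methyl-1-(prop-2-en-1-yl)bicyclo[3.2.1]octan-8-one (aryl endo; C3 and C4 epimers)
Conditions: DBU (0.3 equiv), CH2Cl2, 0 °C to rt
Reagents that add atoms: none
Why: Intramolecular aldol addition: the ketone enolises only towards C5 and attacks the aldehyde in a 6-exo-trig closure forming C4–C5; the tether from C1 reaches only the face of C5 cis to the aryl group, which fixes C5 and places aryl endo. Dehydration is impossible because C5 becomes quaternary, and the amine base leaves the aryl silyl ether intact.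

Step 12
Reactants: 21 bicyclic aldol from step 11
Product: 22 (1S,5S,6S,7R)-6-[3-(tert-butyldimethylsilyloxy)-4-methoxyphenyl]-3,5-dimethoxy-7-methyl-1-(prop-2-en-1-yl)bicyclo[3.2.1]octane-4,8-dione (C3 epimers)
Conditions: Dess–Martin periodinane, CH2Cl2, rt
Reagents that add atoms: none
Why: Dess–Martin oxidation of the secondary alcohol under neutral conditions, which spares the non-enolisable β-diketone from retro-Claisen cleavage; the C4 epimers converge.

Step 13
Reactants: 22 diketone from step 12
Product: 23 (1S,5R,6S,7R)-4-(tert-butyldimethylsilyloxy)-6-[3-(tert-butyldimethylsilyloxy)-4-methoxyphenyl]-3,5-dimethoxy-7-methyl-1-(prop-2-en-1-yl)bicyclo[3.2.1]oct-3-en-8-one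
Conditions: TBSOTf, Et3N, CH2Cl2, 0 °C
Reagents that add atoms: tert-butyldimethylsilyl trifluoromethanesulfonate, CC(C)(C)[Si](C)(C)OS(=O)(=O)C(F)(F)F
Why: Soft enolisation and O-silylation: C3–H is the only α-hydrogen of the diketone, so one enol silane forms and both C3 epimers converge. The C4 carbonyl and its α-methoxy group are thereby masked for step 14.

Step 14
Reactants: 23 enol silane ketone from step 13
Product: 24 (1S,5S,6S,7R,8S)-4-(tert-butyldimethylsilyloxy)-6-[3-(tert-butyldimethylsilyloxy)-4-methoxyphenyl]-3,5-dimethoxy-7-methyl-1-(prop-2-en-1-yl)bicyclo[3.2.1]oct-3-en-8-ol (hydroxyl syn to C2–C4)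
Conditions: SmI2, H2O, Et3N, THF, 0 °C
Reagents that add atoms: none
Why: Electron-transfer reduction of the ketone: the ketyl and derived carbanion pyramidalise with the bulky samarium-bound oxygen away from the exo C7 methyl, so carbon is protonated on the methyl side and the more stable alcohol forms, as in dissolving-metal reductions of camphor-type ketones where hydride reagents give the opposite epimer. The C5–OMe bond lies in the nodal plane of the C8 ketyl and its loss would need a bridgehead enolate, so no demethoxylation is expected.

Step 15
Reactants: 24 alcohol from step 14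
Product: 25 (1S,3S,5S,6S,7R,8S)-8-hydroxy-6-(3-hydroxy-4-methoxyphenyl)-3,5-dimethoxy-7-methyl-1-(prop-2-en-1-yl)bicyclo[3.2.1]octan-4-one (CNP0209708.1)
Conditions: Bu4NF, AcOH, THF, −78 to 0 °C
Reagents that add atoms: none
Why: Fluoride cleaves the enol silyl ether and the aryl silyl ether; the C4 enolate is C-protonated under kinetic control on the face of C3 that looks at C8, where the C8 hydroxyl about 3 Å above C3 can relay the proton, while the other face is screened by the endo aryl group. The acetic acid buffer suppresses C3 epimerisation and retro-aldol opening.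

## Compound list

1 | isovanillin (3-hydroxy-4-methoxybenzaldehyde) | COc1ccc(C=O)cc1O | starting material
2 | 3-(tert-butyldimethylsilyloxy)-4-methoxybenzaldehyde | COc1ccc(C=O)cc1O[Si](C)(C)C(C)(C)C | intermediate
3 | ethyl (triphenylphosphoranylidene)acetate | CCOC(=O)C=P(c1ccccc1)(c1ccccc1)c1ccccc1 | starting material
4 | allyl bromide | C=CCBr | starting material
5 | (1-ethoxy-1-oxopent-4-en-2-yl)triphenylphosphonium bromide | CCOC(=O)C(CC=C)[P+](c1ccccc1)(c1ccccc1)c1ccccc1.[Br-] | intermediate
6 | ethyl 2-(triphenylphosphoranylidene)pent-4-enoate | CCOC(=O)C(CC=C)=P(c1ccccc1)(c1ccccc1)c1ccccc1 | intermediate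
7 | acetaldehyde | CC=O | starting material
8 | ethyl (2E)-2-ethylidenepent-4-enoate | C/C=C(\CC=C)C(=O)OCC | intermediate
9 | (2E)-2-ethylidene-N-methoxy-N-methylpent-4-enamide | C/C=C(\CC=C)C(=O)N(C)OC | intermediate
10 | (3E)-3-ethylidene-1-methoxyhex-5-en-2-one | C/C=C(\CC=C)C(=O)COC | intermediate
11 | (4E)-1-[3-(tert-butyldimethylsilyloxy)-4-methoxyphenyl]-4-ethylidene-1-hydroxy-2-methoxyhept-6-en-3-one, diastereomer mixture | C/C=C(\CC=C)C(=O)C(OC)C(O)c1ccc(OC)c(O[Si](C)(C)C(C)(C)C)c1 | intermediate
12 | methanesulfonate of 11 at the benzylic hydroxyl | C/C=C(\CC=C)C(=O)C(OC)C(OS(C)(=O)=O)c1ccc(OC)c(O[Si](C)(C)C(C)(C)C)c1 | intermediate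
13 | (1Z,4E)-1-[3-(tert-butyldimethylsilyloxy)-4-methoxyphenyl]-2-methoxy-4-(prop-2-en-1-yl)hexa-1,4-dien-3-one | C/C=C(\CC=C)C(=O)/C(OC)=C/c1ccc(OC)c(O[Si](C)(C)C(C)(C)C)c1 | intermediate
14 | triethylsilane | CC[SiH](CC)CC | starting material
15 | triethyl{[(3R,4S,5R)-4-[3-(tert-butyldimethylsilyloxy)-4-methoxyphenyl]-5-methoxy-3-methyl-2-(prop-2-en-1-yl)cyclopent-1-en-1-yl]oxy}silane (aryl and methyl trans) | C=CCC1=C(O[Si](CC)(CC)CC)[C@H](OC)[C@H](c2ccc(OC)c(O[Si](C)(C)C(C)(C)C)c2)[C@H]1C | intermediate
16 | methoxyacetaldehyde | COCC=O | starting material
17 | 3-(dimethylamino)-2-methoxypropanal | COC(CN(C)C)C=O | intermediate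
18 | 2-methoxyacrolein (2-methoxyprop-2-enal) | C=C(OC)C=O | intermediate
19 | triethylsilyl enol ether of aldehyde 20 | C=CC[C@@]1(CC(OC)=CO[Si](CC)(CC)CC)C(=O)[C@H](OC)[C@H](c2ccc(OC)c(O[Si](C)(C)C(C)(C)C)c2)[C@H]1C | intermediate
20 | 3-[(1S,2R,3S,4R)-3-[3-(tert-butyldimethylsilyloxy)-4-methoxyphenyl]-4-methoxy-2-methyl-5-oxo-1-(prop-2-en-1-yl)cyclopentyl]-2-methoxypropanal, both epimers at the propanal α-carbon | C=CC[C@@]1(CC(OC)C=O)C(=O)[C@H](OC)[C@H](c2ccc(OC)c(O[Si](C)(C)C(C)(C)C)c2)[C@H]1C | intermediate
21 | (1S,5R,6S,7R)-6-[3-(tert-butyldimethylsilyloxy)-4-methoxyphenyl]-4-hydroxy-3,5-dimethoxy-7-methyl-1-(prop-2-en-1-yl)bicyclo[3.2.1]octan-8-one, aryl endo, methyl exo, C3 and C4 epimers | C=CC[C@]12CC(OC)C(O)[C@](OC)([C@H](c3ccc(OC)c(O[Si](C)(C)C(C)(C)C)c3)[C@H]1C)C2=O | intermediate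
22 | (1S,5S,6S,7R)-6-[3-(tert-butyldimethylsilyloxy)-4-methoxyphenyl]-3,5-dimethoxy-7-methyl-1-(prop-2-en-1-yl)bicyclo[3.2.1]octane-4,8-dione, C3 epimers | C=CC[C@]12CC(OC)C(=O)[C@](OC)([C@H](c3ccc(OC)c(O[Si](C)(C)C(C)(C)C)c3)[C@H]1C)C2=O | intermediate
23 | (1S,5R,6S,7R)-4-(tert-butyldimethylsilyloxy)-6-[3-(tert-butyldimethylsilyloxy)-4-methoxyphenyl]-3,5-dimethoxy-7-methyl-1-(prop-2-en-1-yl)bicyclo[3.2.1]oct-3-en-8-one | C=CC[C@]12CC(OC)=C(O[Si](C)(C)C(C)(C)C)[C@](OC)([C@H](c3ccc(OC)c(O[Si](C)(C)C(C)(C)C)c3)[C@H]1C)C2=O | intermediate
24 | (1S,5S,6S,7R,8S)-4-(tert-butyldimethylsilyloxy)-6-[3-(tert-butyldimethylsilyloxy)-4-methoxyphenyl]-3,5-dimethoxy-7-methyl-1-(prop-2-en-1-yl)bicyclo[3.2.1]oct-3-en-8-ol, hydroxyl syn to C2–C4 | C=CC[C@]12CC(OC)=C(O[Si](C)(C)C(C)(C)C)[C@](OC)([C@H](c3ccc(OC)c(O[Si](C)(C)C(C)(C)C)c3)[C@H]1C)[C@H]2O | intermediate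
25 | (1S,3S,5S,6S,7R,8S)-8-hydroxy-6-(3-hydroxy-4-methoxyphenyl)-3,5-dimethoxy-7-methyl-1-(prop-2-en-1-yl)bicyclo[3.2.1]octan-4-one (CNP0209708.1) | C=CC[C@]12C[C@H](OC)C(=O)[C@](OC)([C@H](c3ccc(OC)c(O)c3)[C@H]1C)[C@H]2O | target

## Step count and least certain steps

Total: 15 steps. Longest linear sequence: 13 steps (steps 2–8 and 10–15, from ylide 3); steps 1 and 9 are one-step side branches.

**Step 8 (key step, new combination).**
- What may go wrong: the silyl cation released after hydride transfer may act as an achiral chain-carrying Lewis acid and erode enantiocontrol. Proton loss from C6 may outrun hydride capture. Hydride may be delivered to the benzylic terminus of the open cation before ring closure. The product enol silane may be protodesilylated by the acid.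
- Fallback (known chemistry): from 13 and 14, the established stoichiometric BF3·OEt2/Et3SiH reductive Nazarov cyclisation in CH2Cl2 at −78 °C, quenched with Et3N so that the silyl enol ether survives. The trans relation still comes from conrotation, but the product is the racemate, 15 together with its mirror image, the (3S,4R,5S)-enol silane F1. The enantiomers are separated by preparative chromatography on a chiral stationary phase, and the route is rejoined at 15.

**Step 10.**
- What may go wrong: competing 1,2-addition to the aldehyde carbonyl, polymerisation of the acceptor, and erosion of facial selectivity, because the attacked face of C1 also carries the C5 methoxy and C6 aryl groups.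
- Fallback: from 15, TiCl4-promoted Mukaiyama–Michael addition to commercial methyl 2-methoxyacrylate. An ester cannot undergo 1,2-addition and is activated by chelation through its α-methoxy group. This gives the keto ester methyl 3-[(1S,2R,3S,4R)-3-aryl-4-methoxy-2-methyl-5-oxo-1-allylcyclopentyl]-2-methoxypropanoate F2. Intramolecular Claisen condensation of its C5 enolate with KN(SiMe3)2 (2 equiv; the second equivalent traps the product as its C3 enolate) then gives diketone 22 directly. The route is rejoined at 22, and steps 11 and 12 are not needed.

**Step 14.**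
- What may go wrong: delivery of hydrogen to the face of C8 remote from the methyl group (poor facial selectivity), or loss of the enol silyl ether in the aqueous amine medium.
- Fallback: from 23, NaBH4 in MeOH/THF at 0 °C, which is expected to attack from the open six-ring face and give mainly the C8 epimer F3 (hydroxyl syn to C6–C7). A Meerwein–Ponndorf–Verley/Oppenauer equilibration follows (Al(Oi-Pr)3, i-PrOH, catalytic acetone, toluene, 80 °C). It converts F3 through the ketone into the more stable epimer 24, in which the hydroxyl avoids the exo methyl group. The route is rejoined at 24.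

**Step 15.**
- What may go wrong: protonation on the face of C3 next to the endo aryl group, epimerisation at C3 after protonation, or retro-aldol opening of the β-hydroxy ketone under basic fluoride.
- Fallback: from 24, if the C3 epimer F4 (methoxy group syn to C8) predominates, control is changed from kinetic to thermodynamic. F4 and 25 are equilibrated with DBU in benzene, a non-polar medium that favours the axial α-methoxy ketone because its C–O and C=O dipoles are opposed. 25 is removed by chromatography and the remainder is recycled, so the route comes back at 25. This works only if 25 is competitive at equilibrium, which is not assured.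

## Further compounds

F1 | step 8 | triethyl{[(3S,4R,5S)-4-[3-(tert-butyldimethylsilyloxy)-4-methoxyphenyl]-5-methoxy-3-methyl-2-(prop-2-en-1-yl)cyclopent-1-en-1-yl]oxy}silane (enantiomer of 15) | C=CCC1=C(O[Si](CC)(CC)CC)[C@@H](OC)[C@@H](c2ccc(OC)c(O[Si](C)(C)C(C)(C)C)c2)[C@@H]1C
F2 | step 10 | methyl 3-[(1S,2R,3S,4R)-3-[3-(tert-butyldimethylsilyloxy)-4-methoxyphenyl]-4-methoxy-2-methyl-5-oxo-1-(prop-2-en-1-yl)cyclopentyl]-2-methoxypropanoate | C=CC[C@@]1(CC(OC)C(=O)OC)C(=O)[C@H](OC)[C@H](c2ccc(OC)c(O[Si](C)(C)C(C)(C)C)c2)[C@H]1C
F3 | step 14 | C8 epimer of 24 (hydroxyl syn to C6–C7) | C=CC[C@]12CC(OC)=C(O[Si](C)(C)C(C)(C)C)[C@](OC)([C@H](c3ccc(OC)c(O[Si](C)(C)C(C)(C)C)c3)[C@H]1C)[C@@H]2O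
F4 | step 15 | C3 epimer of 25 (methoxy group syn to C8) | C=CC[C@]12C[C@@H](OC)C(=O)[C@](OC)([C@H](c3ccc(OC)c(O)c3)[C@H]1C)[C@H]2O
A1 | alternative 1 | spiro-cyclobutene cyclopentane with 2-methoxyacryloyl group at C5 and silyl ether at C8 | C=C(OC)C(=O)[C@]1(OC)[C@H](c2ccc(OC)c(O[Si](C)(C)C(C)(C)C)c2)[C@@H](C)[C@@]3(CC=C3)[C@@H]1O[Si](C)(C)C(C)(C)C
A2 | alternative 1 | 1-allyl-3-methoxybicyclo[3.2.1]oct-2-en-4-one, C8 silyl ether | C=CC[C@]12C=C(OC)C(=O)[C@](OC)([C@H](c3ccc(OC)c(O[Si](C)(C)C(C)(C)C)c3)[C@H]1C)[C@H]2O[Si](C)(C)C(C)(C)C
A3 | alternative 2 | bicyclo[2.2.2]octenone with bridgehead C4 hydroxyl, C5 ketone and C8 dimethyl ketal | C=CC[C@]12C=C(OC)[C@@](O)(C(=O)C2(OC)OC)[C@H](c3ccc(OC)c(O[Si](C)(C)C(C)(C)C)c3)[C@H]1C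
A4 | alternative 2 | 5-hydroxy-3-methoxybicyclo[3.2.1]oct-2-en-4-one, C8 dimethyl ketal | C=CC[C@]12C=C(OC)C(=O)[C@](O)([C@H](c3ccc(OC)c(O[Si](C)(C)C(C)(C)C)c3)[C@H]1C)C2(OC)OC
A5 | alternative 3 | (4S)-2-allyl-4-[3-(tert-butyldimethylsilyloxy)-4-methoxyphenyl]-5-methoxycyclopent-2-enone | C=CCC1=C[C@@H](c2ccc(OC)c(O[Si](C)(C)C(C)(C)C)c2)C(OC)C1=O
A6 | alternative 3 | 4-hydroxybicyclo[3.2.1]octan-8-one aldol | C=CC[C@]12C[C@H](OC)[C@@H](O)[C@](OC)([C@H](c3ccc(OC)c(O[Si](C)(C)C(C)(C)C)c3)[C@H]1C)C2=O
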